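**Plan**

Numbering used: ring C1–C14 (C1 = ring CH; alkenes C3=C4, C7=C8, C11=C12), C15 = carbinol carbon, C16 = chain CH2 on C15.
Cuts: (i) C15–C16, giving a homogeranyl boronic ester and the C15–H triisopropylbenzoate of the macrocyclic secondary alcohol; (ii) ring bond C13–C14 (sulfonyl carbanion plus allylic bromide); (iii) C1–C2, back to ethyl (3R)-3-hydroxybutanoate 1 and (2E,6E)-farnesyl bromide 2.
Enabling feature: C15 carries only CH3, the ring C1–H and the primary C16H2, so it is the formal product of replacing the C15–H of a secondary ester by a primary alkyl group that migrates from boron; the ring carbons are C1/C14 (C2 and C1 of the hydroxybutanoate) plus the twelve backbone carbons of farnesyl (C2–C13).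
Forward order: C1–C2 alkylation; C14 ester turned into CH2SO2Ph; terminal (E)-methyl (C13) turned into CH2Br; 14-membered ring closed at C13–C14; sulfone removed; side chain joined last at C15–C16.
Stereochemistry: C15 from the chiral pool (1); C1 by anti-selective Fráter–Seebach alkylation; quaternary C15 by stereospecific lithiation–borylation–oxidation (C–H replaced by C–C with retention, independent of C1); E alkenes from 2, from geranyl bromide and from E-selective SeO2 oxidation.

Key step: step 13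

Remark: commercial (2E,6E)-farnesyl bromide and geranyl bromide are taken as pure E isomers; lithiation and borylation are taken to occur with retention and the 1,2-shift with inversion at C15, as is established for this reaction class.

**Route**

Step 1
Reactants: 1 ethyl (3R)-3-hydroxybutanoate; 2 (2E,6E)-farnesyl bromide
Product: 4 ethyl (2R,3R)-3-hydroxy-2-[(2E,6E)-3,7,11-trimethyldodeca-2,6,10-trien-1-yl]butanoate, via dilithium alkoxide–enolate 3 (not isolated)
Conditions: LiN(iPr)2 (2.2 equiv), THF, −50 → −20 °C; then 2, DMPU, −78 → −10 °C; H2O quench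
Reagents that add atoms: none
Why: Fráter–Seebach alkylation: the lithium-chelated alkoxide–enolate should be alkylated by the primary allylic bromide on the face away from the C15 methyl group, which sets C1 anti to the C15 hydroxyl (2R,3R).

Step 2
Reactants: 4 ethyl (2R,3R)-3-hydroxy-2-[(2E,6E)-3,7,11-trimethyldodeca-2,6,10-trien-1-yl]butanoate
Product: 5 (2S,3R)-2-[(2E,6E)-3,7,11-trimethyldodeca-2,6,10-trien-1-yl]butane-1,3-diol
Conditions: LiAlH4, THF, 0 °C; H2O quench
Reagents that add atoms: none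
Why: Hydride reduction of the ester to the primary alcohol (C14) should leave the isolated trisubstituted alkenes and both stereocentres untouched.

Step 3
Reactants: 5 (2S,3R)-2-[(2E,6E)-3,7,11-trimethyldodeca-2,6,10-trien-1-yl]butane-1,3-diol
Product: 6 (2R,3R,5E,9E)-6,10,14-trimethyl-3-[(phenylsulfanyl)methyl]pentadeca-5,9,13-trien-2-ol
Conditions: PhSSPh, PBu3, pyridine, rt
Reagents that add atoms: diphenyl disulfide c1ccc(SSc2ccccc2)cc1
Why: Hata thioetherification goes through an alkoxyphosphonium salt that should form and be displaced by thiolate much faster at the primary C14 hydroxyl than at the α-branched secondary C15 hydroxyl.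

Step 4
Reactants: 6 (2R,3R,5E,9E)-6,10,14-trimethyl-3-[(phenylsulfanyl)methyl]pentadeca-5,9,13-trien-2-ol
Product: 8 (2R,3R,5E,9E)-6,10,14-trimethyl-3-[(phenylsulfanyl)methyl]pentadeca-5,9,13-trien-2-yl 2,4,6-tri(propan-2-yl)benzoate, via sodium alkoxide 7 (not isolated)
Conditions: NaH, THF, 0 °C → rt; then 2,4,6-tri(propan-2-yl)benzoyl chloride, 60 °C
Reagents that add atoms: 2,4,6-tri(propan-2-yl)benzoyl chloride CC(C)c1cc(C(C)C)c(C(Cl)=O)c(C(C)C)c1
Why: O-acylation of the alkoxide by the hindered aroyl chloride (addition–elimination at the acyl carbon) installs the activating ester for the key step without touching the C15–O bond, so the C15 configuration is retained.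

Step 5
Reactants: 8 (2R,3R,5E,9E)-6,10,14-trimethyl-3-[(phenylsulfanyl)methyl]pentadeca-5,9,13-trien-2-yl 2,4,6-tri(propan-2-yl)benzoate
Product: 9 (2R,3R,5E,9E)-3-[(benzenesulfonyl)methyl]-6,10,14-trimethylpentadeca-5,9,13-trien-2-yl 2,4,6-tri(propan-2-yl)benzoate
Conditions: (NH4)6Mo7O24·4H2O (cat.), 30% H2O2 (aq), EtOH, 0 °C → rt
Reagents that add atoms: hydrogen peroxide OO
Why: Molybdate-catalysed peroxide oxidation of sulfide to sulfone is fast at sulfur and should leave trisubstituted alkenes and the hindered ester alone.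

Step 6
Reactants: 9 (2R,3R,5E,9E)-3-[(benzenesulfonyl)methyl]-6,10,14-trimethylpentadeca-5,9,13-trien-2-yl 2,4,6-tri(propan-2-yl)benzoate
Product: 10 (2R,3R,5E,9E,13E)-3-[(benzenesulfonyl)methyl]-15-hydroxy-6,10,14-trimethylpentadeca-5,9,13-trien-2-yl 2,4,6-tri(propan-2-yl)benzoate
Conditions: SeO2 (cat.), tBuOOH (70% aq), salicylic acid (cat.), CH2Cl2, 0 °C → rt, stopped at partial conversion
Reagents that add atoms: tert-butyl hydroperoxide CC(C)(C)OO
Why: Riley allylic oxidation (ene reaction, then [2,3]-sigmatropic shift) should attack the most accessible terminal isopropylidene group, and there the (E)-methyl group, giving the (E)-allylic alcohol at C13.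

Step 7
Reactants: 10 (2R,3R,5E,9E,13E)-3-[(benzenesulfonyl)methyl]-15-hydroxy-6,10,14-trimethylpentadeca-5,9,13-trien-2-yl 2,4,6-tri(propan-2-yl)benzoate
Product: 11 (2R,3R,5E,9E,13E)-3-[(benzenesulfonyl)methyl]-15-bromo-6,10,14-trimethylpentadeca-5,9,13-trien-2-yl 2,4,6-tri(propan-2-yl)benzoate
Conditions: CBr4, PPh3, CH2Cl2, 0 °C
Reagents that add atoms: tetrabromomethane BrC(Br)(Br)Br
Why: Appel bromination converts the primary allylic alcohol into the bromide by SN2 displacement of the oxyphosphonium group, under neutral conditions that should keep the alkene geometry.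

Step 8
Reactants: 11 (2R,3R,5E,9E,13E)-3-[(benzenesulfonyl)methyl]-15-bromo-6,10,14-trimethylpentadeca-5,9,13-trien-2-yl 2,4,6-tri(propan-2-yl)benzoate
Product: 13 (1R)-1-[(1R,3E,7E,11E)-14-(benzenesulfonyl)-4,8,12-trimethylcyclotetradeca-3,7,11-trien-1-yl]ethyl 2,4,6-tri(propan-2-yl)benzoate (both C14 epimers), via α-lithio sulfone 12 (not isolated)
Conditions: LiN(iPr)2 (1.5 equiv), THF, −78 → 0 °C, slow addition of 11 (final concentration about 0.002 M); H2O quench
Reagents that add atoms: none
Why: Intramolecular SN2 alkylation of the α-sulfonyl carbanion (C14) by the primary allylic bromide (C13) under high dilution is a standard closure of cembrane-type 14-membered carbocycles; the new C14 centre is of no consequence because the sulfone is removed in step 9.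

Step 9
Reactants: 13 (1R)-1-[(1R,3E,7E,11E)-14-(benzenesulfonyl)-4,8,12-trimethylcyclotetradeca-3,7,11-trien-1-yl]ethyl 2,4,6-tri(propan-2-yl)benzoate
Product: 14 (1R)-1-[(1R,3E,7E,11E)-4,8,12-trimethylcyclotetradeca-3,7,11-trien-1-yl]ethyl 2,4,6-tri(propan-2-yl)benzoate
Conditions: sodium amalgam (Na/Hg, 6% Na), MeOH–THF, −20 °C → rt
Reagents that add atoms: none
Why: Reductive desulfonylation by electron transfer cleaves the C14–S bond and methanol protonates C14; the benzoate is γ and not β to the sulfone, so no Julia-type elimination can occur, and C1 and C15 are not touched.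

Step 10
Reactants: 15 geranyl bromide; 16 thioanisole
Product: 18 [(3E)-4,8-dimethylnona-3,7-dien-1-yl](phenyl)sulfane, via (phenylsulfanyl)methyllithium 17 (not isolated)
Conditions: 16, nBuLi, DABCO, THF, 0 °C; then 15, −78 °C → rt
Reagents that add atoms: none
Why: SN2 alkylation of the sulfur-stabilised carbanion at the primary carbon of the allylic bromide adds the one carbon that becomes C16 and keeps the E alkene.

Step 11
Reactants: 18 [(3E)-4,8-dimethylnona-3,7-dien-1-yl](phenyl)sulfane
Product: 19 (3E)-1-iodo-4,8-dimethylnona-3,7-diene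
Conditions: MeI (excess), NaI (cat.), DMF, 75 °C
Reagents that add atoms: iodomethane CI
Why: S-methylation gives a sulfonium salt that iodide displaces at the primary homoallylic carbon (SN2), with thioanisole as the leaving group.

Step 12
Reactants: 19 (3E)-1-iodo-4,8-dimethylnona-3,7-diene
Product: 22 2-[(3E)-4,8-dimethylnona-3,7-dien-1-yl]-5,5-dimethyl-1,3,2-dioxaborinane, via homogeranyllithium 20 (not isolated), via lithium trimethoxyborate 21 (not isolated)
Conditions: tBuLi (2.1 equiv), Et2O–pentane, −78 °C; B(OMe)3, −78 °C → rt; 2,2-dimethylpropane-1,3-diol, rt; H2O wash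
Reagents that add atoms: trimethyl borate COB(OC)OC; 2,2-dimethylpropane-1,3-diol CC(C)(CO)CO
Why: Lithium–iodine exchange is a polar process that should not scramble the homoallylic alkene; borylation of the alkyllithium and transesterification then give the unhindered neopentyl glycol boronic ester needed for the key step.

Step 13
Reactants: 14 (1R)-1-[(1R,3E,7E,11E)-4,8,12-trimethylcyclotetradeca-3,7,11-trien-1-yl]ethyl 2,4,6-tri(propan-2-yl)benzoate; 22 2-[(3E)-4,8-dimethylnona-3,7-dien-1-yl]-5,5-dimethyl-1,3,2-dioxaborinane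
Product: 26 colleterpenol [(2S,5E)-6,10-dimethyl-2-[(1R,3E,7E,11E)-4,8,12-trimethylcyclotetradeca-3,7,11-trien-1-yl]undeca-5,9-dien-2-ol], via lithiated benzoate 23 (not isolated), via boronate complex 24 (not isolated), via tertiary boronic ester 25 (not isolated)
Conditions: 14, sBuLi (1.3 equiv), TMEDA (6 equiv), cyclopentyl methyl ether, −60 °C; 22 (1.5 equiv), −60 → 50 °C; then 2 M NaOH (aq), 30% H2O2 (aq), THF, 0 °C → rt
Reagents that add atoms: hydrogen peroxide OO
Why: The ester carbonyl of 14 directs sBuLi·TMEDA to the C15–H bond and gives the configurationally stable α-acyloxy alkyllithium 23 with retention; 22 adds with retention at carbon to form boronate 24, whose C16H2 group shifts from boron to C15 anti-periplanar to the departing triisopropylbenzoate (inversion at C15), and alkaline peroxide then replaces boron in 25 by hydroxyl with retention. The closest known reaction type is the lithiation–borylation of secondary dialkyl 2,4,6-triisopropylbenzoates with neopentyl glycol boronic esters, followed by oxidation to tertiary alcohols. No ring is closed in this step. The only new stereocentre, C15, is set stereospecifically by the (R) configuration of the C15–H centre of 14 (formal replacement of H by C16 with retention while oxygen stays in place), not by C1, whose two ring arms differ too little to direct an addition to a C15 ketone. The step needs deprotonation at C15–H in preference to the many allylic positions and complete transfer of the primary alkyl group: the first is secured by complexation of the base to the benzoate carbonyl, which its two ortho isopropyl groups shield from addition, the second by the unhindered neopentyl glycol ester and the good migratory aptitude of a primary alkyl group.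

**Compound list**

1 | ethyl (3R)-3-hydroxybutanoate | C[C@@H](O)CC(=O)OCC | starting material
2 | (2E,6E)-farnesyl bromide [(2E,6E)-1-bromo-3,7,11-trimethyldodeca-2,6,10-triene] | CC(C)=CCC/C(C)=C/CC/C(C)=C/CBr | starting material
3 | dilithium alkoxide–enolate of 1 (chelated dianion) | C[C@@H](O[Li])/C=C(/OCC)O[Li] | intermediate
4 | ethyl (2R,3R)-3-hydroxy-2-[(2E,6E)-3,7,11-trimethyldodeca-2,6,10-trien-1-yl]butanoate | C[C@@H](O)[C@@H](C/C=C(\C)CC/C=C(\C)CCC=C(C)C)C(=O)OCC | intermediate
5 | (2S,3R)-2-[(2E,6E)-3,7,11-trimethyldodeca-2,6,10-trien-1-yl]butane-1,3-diol | C[C@@H](O)[C@@H](C/C=C(\C)CC/C=C(\C)CCC=C(C)C)CO | intermediate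
6 | (2R,3R,5E,9E)-6,10,14-trimethyl-3-[(phenylsulfanyl)methyl]pentadeca-5,9,13-trien-2-ol | C[C@@H](O)[C@@H](C/C=C(\C)CC/C=C(\C)CCC=C(C)C)CSc1ccccc1 | intermediate
7 | sodium alkoxide of 6 | [Na+].C[C@@H]([O-])[C@@H](C/C=C(\C)CC/C=C(\C)CCC=C(C)C)CSc1ccccc1 | intermediate
8 | (2R,3R,5E,9E)-6,10,14-trimethyl-3-[(phenylsulfanyl)methyl]pentadeca-5,9,13-trien-2-yl 2,4,6-tri(propan-2-yl)benzoate | C[C@@H](OC(=O)c1c(C(C)C)cc(C(C)C)cc1C(C)C)[C@@H](C/C=C(\C)CC/C=C(\C)CCC=C(C)C)CSc2ccccc2 | intermediate
9 | (2R,3R,5E,9E)-3-[(benzenesulfonyl)methyl]-6,10,14-trimethylpentadeca-5,9,13-trien-2-yl 2,4,6-tri(propan-2-yl)benzoate | C[C@@H](OC(=O)c1c(C(C)C)cc(C(C)C)cc1C(C)C)[C@@H](C/C=C(\C)CC/C=C(\C)CCC=C(C)C)CS(=O)(=O)c2ccccc2 | intermediate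
10 | (2R,3R,5E,9E,13E)-3-[(benzenesulfonyl)methyl]-15-hydroxy-6,10,14-trimethylpentadeca-5,9,13-trien-2-yl 2,4,6-tri(propan-2-yl)benzoate | C[C@@H](OC(=O)c1c(C(C)C)cc(C(C)C)cc1C(C)C)[C@@H](C/C=C(\C)CC/C=C(\C)CC/C=C(\C)CO)CS(=O)(=O)c2ccccc2 | intermediate
11 | (2R,3R,5E,9E,13E)-3-[(benzenesulfonyl)methyl]-15-bromo-6,10,14-trimethylpentadeca-5,9,13-trien-2-yl 2,4,6-tri(propan-2-yl)benzoate | C[C@@H](OC(=O)c1c(C(C)C)cc(C(C)C)cc1C(C)C)[C@@H](C/C=C(\C)CC/C=C(\C)CC/C=C(\C)CBr)CS(=O)(=O)c2ccccc2 | intermediate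
12 | α-lithio sulfone of 11 (lithium on the sulfonyl-bearing carbon C14) | C[C@@H](OC(=O)c1c(C(C)C)cc(C(C)C)cc1C(C)C)[C@@H](C/C=C(\C)CC/C=C(\C)CC/C=C(\C)CBr)C([Li])S(=O)(=O)c2ccccc2 | intermediate
13 | (1R)-1-[(1R,3E,7E,11E)-14-(benzenesulfonyl)-4,8,12-trimethylcyclotetradeca-3,7,11-trien-1-yl]ethyl 2,4,6-tri(propan-2-yl)benzoate (both C14 epimers) | C[C@@H](OC(=O)c1c(C(C)C)cc(C(C)C)cc1C(C)C)[C@H]2C/C=C(\C)CC/C=C(\C)CC/C=C(\C)CC2S(=O)(=O)c3ccccc3 | intermediate
14 | (1R)-1-[(1R,3E,7E,11E)-4,8,12-trimethylcyclotetradeca-3,7,11-trien-1-yl]ethyl 2,4,6-tri(propan-2-yl)benzoate | C[C@@H](OC(=O)c1c(C(C)C)cc(C(C)C)cc1C(C)C)[C@H]2C/C=C(\C)CC/C=C(\C)CC/C=C(\C)CC2 | intermediate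
15 | geranyl bromide [(2E)-1-bromo-3,7-dimethylocta-2,6-diene] | CC(C)=CCC/C(C)=C/CBr | starting material
16 | thioanisole (methyl phenyl sulfide) | CSc1ccccc1 | starting material
17 | (phenylsulfanyl)methyllithium | [Li]CSc1ccccc1 | intermediate
18 | [(3E)-4,8-dimethylnona-3,7-dien-1-yl](phenyl)sulfane (homogeranyl phenyl sulfide) | CC(C)=CCC/C(C)=C/CCSc1ccccc1 | intermediate
19 | (3E)-1-iodo-4,8-dimethylnona-3,7-diene (homogeranyl iodide) | CC(C)=CCC/C(C)=C/CCI | intermediate
20 | homogeranyllithium [(3E)-4,8-dimethylnona-3,7-dien-1-yllithium] | CC(C)=CCC/C(C)=C/CC[Li] | intermediate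
21 | lithium [(3E)-4,8-dimethylnona-3,7-dien-1-yl]trimethoxyborate | [Li+].CO[B-](OC)(OC)CC/C=C(\C)CCC=C(C)C | intermediate
22 | 2-[(3E)-4,8-dimethylnona-3,7-dien-1-yl]-5,5-dimethyl-1,3,2-dioxaborinane | CC(C)=CCC/C(C)=C/CCB1OCC(C)(C)CO1 | intermediate
23 | α-lithiated benzoate of 14 (lithium in place of the C15 hydrogen, configuration retained) | C[C@@]([Li])(OC(=O)c1c(C(C)C)cc(C(C)C)cc1C(C)C)[C@H]2C/C=C(\C)CC/C=C(\C)CC/C=C(\C)CC2 | intermediate
24 | lithium boronate complex (C15 bound to tetracoordinate boron that carries the homogeranyl group and the neopentyl glycol ester) | [Li+].C[C@@]([B-]3(CC/C=C(\C)CCC=C(C)C)OCC(C)(C)CO3)(OC(=O)c1c(C(C)C)cc(C(C)C)cc1C(C)C)[C@H]2C/C=C(\C)CC/C=C(\C)CC/C=C(\C)CC2 | intermediate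
25 | 2-[(2R,5E)-6,10-dimethyl-2-[(1R,3E,7E,11E)-4,8,12-trimethylcyclotetradeca-3,7,11-trien-1-yl]undeca-5,9-dien-2-yl]-5,5-dimethyl-1,3,2-dioxaborinane | C[C@](B3OCC(C)(C)CO3)(CC/C=C(\C)CCC=C(C)C)[C@H]2C/C=C(\C)CC/C=C(\C)CC/C=C(\C)CC2 | intermediate
26 | colleterpenol [(2S,5E)-6,10-dimethyl-2-[(1R,3E,7E,11E)-4,8,12-trimethylcyclotetradeca-3,7,11-trien-1-yl]undeca-5,9-dien-2-ol] | CC(C)=CCC/C(C)=C/CC[C@](C)(O)[C@H]1C/C=C(\C)CC/C=C(\C)CC/C=C(\C)CC1 | target

**Count**

Total steps: 13. Longest linear sequence: 10 steps (steps 1–9 and 13); the boronic ester 22 takes 3 steps (10–12).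

**Steps most likely to fail**

1. Step 13. The α-deprotonation of the secondary benzoate may be slow or incomplete because the C15–H bond sits next to the branched ring carbon C1. Formation of the crowded boronate may also be reversible, which would return 14 or erode the stereochemical fidelity. The fallback sets out from 14 and gives up stereocontrol at C15 for a plain carbonyl addition. Reductive removal of the ester (LiAlH4, THF, reflux) would give (1R)-1-[(1R,3E,7E,11E)-4,8,12-trimethylcyclotetradeca-3,7,11-trien-1-yl]ethan-1-ol F1. Dess–Martin oxidation would give the methyl ketone 1-[(1R,3E,7E,11E)-4,8,12-trimethylcyclotetradeca-3,7,11-trien-1-yl]ethan-1-one F2. Addition of homogeranyllithium 20 (THF, −78 °C, to limit enolisation at C1) should then give 26 together with its C15 epimer (2R,5E)-6,10-dimethyl-2-[(1R,3E,7E,11E)-4,8,12-trimethylcyclotetradeca-3,7,11-trien-1-yl]undeca-5,9-dien-2-ol F3, to be separated on AgNO3-impregnated silica. The route is rejoined at 26.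

2. Step 8. Intermolecular alkylation (oligomerisation) may outrun closure of the 14-membered ring, because the carbanion is hard, β-branched and made with a strong base. The fallback sets out from 9 and replaces this by a palladium-catalysed allylic alkylation of a doubly stabilised carbon nucleophile under neutral conditions. C-Acylation of 9 (LiN(iPr)2, 2.1 equiv, then ClCO2Me, THF, −78 °C) would give the α-sulfonyl ester methyl (3R,4R,6E,10E)-2-(benzenesulfonyl)-7,11,15-trimethyl-4-{[2,4,6-tri(propan-2-yl)benzoyl]oxy}-3-... chain ester, described as the C14-methoxycarbonyl derivative of 9 F4. Allylic oxidation as in step 6 would give the C14-methoxycarbonyl derivative of 10 F5. ClCO2Me and pyridine (CH2Cl2, 0 °C) would give the allylic methyl carbonate of F5 F6. Tsuji–Trost macrocyclisation (Pd(PPh3)4, dppe, THF, reflux, slow addition) should give the C14-methoxycarbonyl derivative of 13 F7. Krapcho dealkoxycarbonylation (LiCl, wet DMSO, 150 °C) returns to 13.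

3. Step 6. The oxidation may not discriminate fully between the three trisubstituted alkenes, and over-oxidation to the enal may lower conversion to the alcohol. The fallback sets out from 9 and builds the (E)-allylic alcohol by degradation and olefination instead of C–H oxidation. NBS in aqueous THF (terminal-selective bromohydrin formation) would give the 13-bromo-14-hydroxy-13,14-dihydro derivative of 9 F8. K2CO3 in MeOH would give the 13,14-epoxide of 9 F9. HIO4 cleavage (THF–Et2O) would give the trisnor C13 aldehyde F10. Wittig reaction with Ph3P=C(CH3)CO2Et (CH2Cl2, rt) should give the (E)-2-methyl enoate, the ethyl ester at the oxidation level of the C15 acid of 10 F11. Reduction with iBu2AlH (CH2Cl2, −78 °C), which the hindered benzoate should survive, returns to 10.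

**Further compounds**

F1 | step 13 | (1R)-1-[(1R,3E,7E,11E)-4,8,12-trimethylcyclotetradeca-3,7,11-trien-1-yl]ethan-1-ol | C[C@@H](O)[C@H]1C/C=C(\C)CC/C=C(\C)CC/C=C(\C)CC1
F2 | step 13 | 1-[(1R,3E,7E,11E)-4,8,12-trimethylcyclotetradeca-3,7,11-trien-1-yl]ethan-1-one | CC(=O)[C@H]1C/C=C(\C)CC/C=C(\C)CC/C=C(\C)CC1
F3 | step 13 | C15 epimer of 26, (2R,5E)-6,10-dimethyl-2-[(1R,3E,7E,11E)-4,8,12-trimethylcyclotetradeca-3,7,11-trien-1-yl]undeca-5,9-dien-2-ol | CC(C)=CCC/C(C)=C/CC[C@@](C)(O)[C@H]1C/C=C(\C)CC/C=C(\C)CC/C=C(\C)CC1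
F4 | step 8 | C14-methoxycarbonyl derivative of 9 (α-sulfonyl methyl ester, both C14 epimers) | C[C@@H](OC(=O)c1c(C(C)C)cc(C(C)C)cc1C(C)C)[C@@H](C/C=C(\C)CC/C=C(\C)CCC=C(C)C)C(C(=O)OC)S(=O)(=O)c2ccccc2
F5 | step 8 | C14-methoxycarbonyl derivative of 10 ((E)-allylic alcohol) | C[C@@H](OC(=O)c1c(C(C)C)cc(C(C)C)cc1C(C)C)[C@@H](C/C=C(\C)CC/C=C(\C)CC/C=C(\C)CO)C(C(=O)OC)S(=O)(=O)c2ccccc2
F6 | step 8 | allylic methyl carbonate of F5 | C[C@@H](OC(=O)c1c(C(C)C)cc(C(C)C)cc1C(C)C)[C@@H](C/C=C(\C)CC/C=C(\C)CC/C=C(\C)COC(=O)OC)C(C(=O)OC)S(=O)(=O)c2ccccc2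
F7 | step 8 | C14-methoxycarbonyl derivative of 13 (macrocycle with C14 bearing SO2Ph and CO2Me) | C[C@@H](OC(=O)c1c(C(C)C)cc(C(C)C)cc1C(C)C)[C@H]2C/C=C(\C)CC/C=C(\C)CC/C=C(\C)CC2(C(=O)OC)S(=O)(=O)c3ccccc3
F8 | step 6 | terminal bromohydrin of 9 (13-bromo-14-hydroxy, both C13 epimers) | C[C@@H](OC(=O)c1c(C(C)C)cc(C(C)C)cc1C(C)C)[C@@H](C/C=C(\C)CC/C=C(\C)CCC(Br)C(C)(C)O)CS(=O)(=O)c2ccccc2
F9 | step 6 | terminal 13,14-epoxide of 9 | C[C@@H](OC(=O)c1c(C(C)C)cc(C(C)C)cc1C(C)C)[C@@H](C/C=C(\C)CC/C=C(\C)CCC3OC3(C)C)CS(=O)(=O)c2ccccc2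
F10 | step 6 | trisnor C13 aldehyde from F9 | C[C@@H](OC(=O)c1c(C(C)C)cc(C(C)C)cc1C(C)C)[C@@H](C/C=C(\C)CC/C=C(\C)CCC=O)CS(=O)(=O)c2ccccc2
F11 | step 6 | (E)-2-methyl enoate (ethyl ester) from F10 | C[C@@H](OC(=O)c1c(C(C)C)cc(C(C)C)cc1C(C)C)[C@@H](C/C=C(\C)CC/C=C(\C)CC/C=C(\C)C(=O)OCC)CS(=O)(=O)c2ccccc2
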